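A small charge of free catalyst, 1 mol%, has to work through 0.020 M of substrate. With reagent at 2.00 equiv, the substrate is the limiting reagent, so you keep the books on it.

| setting | west | north | south-west | Monday's | Thursday's | Saturday's | Tuesday's |
|---|---|---|---|---|---|---|---|
| substrate | 0.020 M | 0.010 M | 0.015 M | 0.020 M (fed, over 15 min) | 0.020 M (fed, over 15 min) | 0.020 M | 0.020 M |
| reagent | 2 equiv | 2 equiv | 2 equiv | 2.00 equiv | 2.00 equiv | 2.00 equiv | 2.00 equiv (fed, over 15 min) |
| free catalyst | 1 mol% | 1 mol% | 1 mol% | 1 mol% | 1 mol% | 1 mol% | 1 mol% |
| temperature | 35 °C | 46 °C | 35 °C |  | 40 °C |  | 40 °C |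
| remark | run made earlier | run made earlier | run made earlier | the addition at 0 °C, then warmed to 40 °C; the feed brings no volume worth counting | all else is in the flask from the start; the feed brings no volume worth counting | everything together at the start at 0 °C, warmed to 40 °C at 15 min | all else is in the flask from the start; the feed brings no volume worth counting |
| time |  |  |  | 25 min | 25 min | 25 min | 25 min |

- west (time / min: target / %): 2.00: 2.3; 3.00: 2.6; 6.00: 6.0; 10.0: 9.0; 15.0: 11.6; 25.0: 17.0
- north (time / min: target / %): 1.33: 2.9; 4.00: 4.7; 8.00: 10.4; 10.0: 12.8; 15.0: 16.0; 20.0: 20.6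
- south-west (time / min: target / %): 1.33: 0.9; 4.00: 2.9; 8.00: 5.1; 10.0: 8.0; 15.0: 10.9; 20.0: 12.0

(standard deviation of a reading: 0.5 percentage points)



1. the flask that comes out highest in amount of target, in percent of the substrate charged, or "all alike" when all lie within 1.5 percentage points (Monday's / Thursday's / Saturday's / Tuesday's / all alike)
2. target at the end, in percent of the substrate charged, Monday's
3. target at the end, in percent of the substrate charged, Thursday's
4. target at the end, in percent of the substrate charged, Saturday's
5. target at the end, in percent of the substrate charged, Tuesday's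

Replace each curve by its mean slope over the first 10.0 min. West gives 0.00900 min⁻¹ of the charge and south-west gives 0.00800 min⁻¹, both at 35 °C. So the slope goes as [substrate] to the power 0.409, a rough reading given the scatter. I round it and carry the power 0.500. That power lifts north's 0.0128 min⁻¹ to 0.0181 min⁻¹ at 0.020 M. Interpolating between 35 °C and 46 °C gives my warm rate, 0.0124 min⁻¹. The warm rate is the mean share of the charge turned into target per minute at 40 °C and 0.020 M, over the early part of the curve. Carrying the same trend down gives 9.74 × 10⁻⁴ min⁻¹ at 0 °C.

Now open my ledger for Saturday's. The cold entry is 15 min at that slope, 1.46%. The warm entry is 10.0 min at the warm rate, 12.4%. I book no other loss, so 86.1% stays substrate. For Monday's I book the same warm entry, with the feed running through the cold 15 min. For a flask at 40 °C throughout, west's mean over 25.0 min, scaled to the warm rate, gives 23.4%. Thursday's and Tuesday's each feed one charge, and I set them below that figure. The runs do not separate substrate from reagent, so I leave those two unranked.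

The forecast does rank them. It expects 12.3% for Monday's, 16.5% for Thursday's, 12.7% for Saturday's and 20.5% for Tuesday's, with Tuesday's highest. Of the cold pair it says “The cold flasks effectively get only 10 warm minutes”.

The flasks give 12.8% for Monday's, 17.3% for Thursday's, 12.9% for Saturday's and 20.7% for Tuesday's, so Tuesday's is highest.

    substrate + catalyst intermediate B → catalyst intermediate C (k = 5.30 M⁻¹ s⁻¹, Ea = 40.0 kJ mol⁻¹)
    catalyst intermediate A → catalyst intermediate B (k = 1.30 s⁻¹, Ea = 68.0 kJ mol⁻¹)
    catalyst intermediate C → catalyst intermediate D (k = 0.110 s⁻¹, Ea = 85.0 kJ mol⁻¹)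
    catalyst intermediate D → free catalyst + target (k = 0.580 s⁻¹, Ea = 70.0 kJ mol⁻¹)
    reagent + free catalyst ⇌ catalyst intermediate A (K = 5.40 M⁻¹, k = 2.60 M⁻¹ s⁻¹, Ea = 63.0 kJ mol⁻¹, ΔH = −26.0 kJ mol⁻¹)
    target + free catalyst ⇌ isomer of the product + free catalyst, rate k6*[free catalyst]*[target] forward; the back reaction follows from the equilibrium constant (K = 0.690, k = 13.0 M⁻¹ s⁻¹, Ea = 41.0 kJ mol⁻¹, ΔH = −67.0 kJ mol⁻¹)
    reagent + catalyst intermediate B → spent catalyst (k = 0.0240 M⁻¹ s⁻¹, Ea = 52.0 kJ mol⁻¹)
    (constants at 40 °C)

Tuesday's leads Thursday's by 3.4 percentage points. Monday's and Saturday's stand 0.100 points apart. Spread over its 10.0 min at 40 °C, Monday's target comes to 0.0128 min⁻¹, beside the warm rate of 0.0124 min⁻¹. Now take Monday's with 0.080 M of substrate, equivalents and loading held. The warm rate, scaled by the power 0.500, gives 24.8% for the warm entry. That flask gives 20.8% of target and 7.59% of isomer of the product, with 71% of its substrate left.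

Readings and results come from a simulation with constants of no real substance, noise included.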